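At 120 s, when green and amber had both been read, I divided one run by the other so that time dropped out. Their recipes differ in substrate concentration, while equivalents, loading and portions are alike.

| flask | substrate | coupling partner | initiator | remark | time |
|---|---|---|---|---|---|
| green | 8.500 × 10⁻⁵ M | 3 equiv (in portions, 4) | 1 mol% | run made earlier; portions every 8.0 s |  |
| amber | 2.2 × 10⁻⁴ M | 3 equiv (in portions, 4) | 1 mol% | run made earlier; portions every 8.0 s |  |
| Wednesday's | 2.0 × 10⁻⁴ M | 3.00 equiv (in portions, 4) | 1 mol% | the portions of coupling partner follow each other after 8.0 s, the first at the start | 2.0 min |
| Friday's | 6.0 × 10⁻⁵ M | 3.00 equiv | 1 mol% | everything together at the start | 2.0 min |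

| run | time / s | target / % |
|---|---|---|
| green | 25.0 | 17.6 |
| green | 50.0 | 40.5 |
| green | 80.0 | 58.4 |
| green | 90.0 | 58.3 |
| green | 120 | 67.0 |
| amber | 10.0 | 9.0 |
| amber | 20.0 | 23.4 |
| amber | 30.0 | 38.7 |
| amber | 60.0 | 71.8 |
| amber | 120 | 97.3 |

(readings scatter by 1 percentage point)

- which one finishes higher in amount of target, in percent of the substrate charged ("neither" within 2 percentage points) (Wednesday's / Friday's / neither)
- amount of target at the end, in percent of the substrate charged, Wednesday's
- amount of target at the end, in percent of the substrate charged, Friday's

- where the amount of substrate changes, what is given in equivalents or mol% on it follows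

I took the log-yield, minus the logarithm of the fraction not yet target, as a working measure of how far each run had come. My bench rule was that, for one recipe read at one time, the log-yield goes with a power of the concentration:

green 1.11, amber 3.61, concentration ratio 2.59

exponent = ln(amber / green) / ln(concentration ratio) = 1.24

This reading is the dilution exponent, the power linking log-yield to concentration at equal time and equal dosing. Amber's reading lies close to full yield, so the scatter weighs heavily on it.

Wednesday's flask has amber's portions and lies between the two concentrations, so the rule applied directly:

Wednesday's: 96.0%

Friday's flask lay past the border in two ways. Its concentration is 0.706 of green's, below both runs, and its coupling partner goes in at the start. Green's portions wait 12.0 s on average, so I allowed a factor on the log-yield for the longer exposure: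

exposure factor 1.11

Friday's: 55.0%

The forecast said Wednesday's, with 95% for Wednesday's and 59% for Friday's, higher than my Friday figure, adding that “the uncertainty is wider”.

The flasks gave 94.3% for Wednesday's and 67.9% for Friday's, so Wednesday's finished higher.

    initiator → 2 initiating radical (k = 0.0300 s⁻¹)
    coupling partner + chain carrier → target + initiating radical (k = 1.40 × 10⁶ M⁻¹ s⁻¹)
    substrate + initiating radical → chain carrier (k = 3.20 × 10⁶ M⁻¹ s⁻¹)
    coupling partner → decomposed reagent (k = 0.00290 s⁻¹)
    coupling partner ⇌ dormant form (K = 0.770, k = 0.110 s⁻¹)
    2 chain carrier → ended chains (k = 4.90 × 10⁸ M⁻¹ s⁻¹)

The miss lay in Friday's flask, at 67.9% against my 55.0%. Friday's single charge run at Wednesday's concentration gave 98.2%, so the difference in concentration is the main reason for Friday's gap to Wednesday's, worth 30 percentage points. Reckoned between those two single-charge flasks, the dilution exponent is 1.05, lower than the 1.24 I read from the portion runs. Friday's recipe given in portions gave 56.9%, so the single charge of coupling partner accounts for a part of Friday's yield, 11 points.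

(The earlier runs and the new flask stem from a simulated flask on assumed constants; noise was put on by code.)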